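**Retrosynthetic overview**
1. The C8 exocyclic methylene is unmasked last, by allylic transposition (Pd/formate) of a Δ7-alkene that carries a sacrificial second aryloxy group on C12.
2. Ring B is made in one step by a visible-light, hole-catalysed [4+2] between the ring-A tetrasubstituted alkene (C5=C10) and a (Z)-2-vinylbut-2-ene-1,4-diyl bis(umbelliferyl) ether. This forms C5–C6 and C9–C10 and sets C5, C9 and C10.
3. Ring A is the ring of (S)-carvone: gem-dimethylation (C4), reductive enol triflation, isopropenyl→OAc with retention (C3), and Me cross-coupling (5-Me).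
4. The diene comes from umbelliferone and 1,4-dichlorobut-2-yne by syn-hydrostannation and Stille vinylation.
5. Ring order: A (bought), then B (cycloaddition). The coumarin rings are bought.

Assumption: the SMILES is taken literally. C5 carries CH3, not H, so the core is a C16, cis-fused 4,4,5,10-tetramethyldecalin with 3-OAc, 5-Me, 10-Me and 9-CH2OAr all on one face: (3S,5S,9S,10R).

Drimane numbering is used throughout. C11 is the CH2O on C9, C12 is the =CH2 on C8, β is the face carrying the C10 methyl, and Ar is 2-oxo-2H-chromen-7-yl.

**Step 1**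
Reactants: 1, (S)-(+)-carvone
Product: 2, (5S)-2,6-dimethyl-5-(prop-1-en-2-yl)cyclohex-2-en-1-one (6-methylcarvone, C6 epimer mixture)
Conditions: LDA, THF, −78 °C; MeI, −78 → 0 °C
Reagents that add atoms: iodomethane, CI
Why: Kinetic α′-enolate alkylation of the enone; the new C6 centre is erased in step 2 and the bought stereocentre is not acidic.

**Step 2**
Reactants: 2
Product: 3, (5R)-2,6,6-trimethyl-5-(prop-1-en-2-yl)cyclohex-2-en-1-one (6,6-dimethylcarvone; same spatial arrangement, the descriptor changes only through CIP priorities)
Conditions: LDA, THF/DMPU, −78 → 0 °C; MeI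
Reagents that add atoms: iodomethane, CI
Why: A second α′-enolate alkylation (C6–H is the only α′ proton) installs the future C4 gem-dimethyl group; no new stereocentre is formed.

**Step 3**
Reactants: 3
Product: 4, (5R)-2,6,6-trimethyl-5-(prop-1-en-2-yl)cyclohex-1-en-1-yl triflate
Conditions: L-Selectride, THF, −78 °C; then PhNTf2, −78 °C → rt
Reagents that add atoms: N-phenylbis(trifluoromethanesulfonimide), O=S(=O)(N(c1ccccc1)S(=O)(=O)C(F)(F)F)C(F)(F)F
Why: Conjugate hydride reduction with regiospecific enolate O-triflation; the carbonyl flanked by CMe2 disfavours 1,2-attack, and the isolated isopropenyl group is inert.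

**Step 4**
Reactants: 4
Product: 5, (1S)-2,2,4-trimethyl-3-(trifluoromethylsulfonyloxy)cyclohex-3-en-1-yl acetate
Conditions: O3, CH2Cl2/MeOH, −78 °C (Sudan III end-point); concentrate; Ac2O, Et3N, cat. DMAP, CH2Cl2, 0 → 40 °C
Reagents that add atoms: ozone, [O-][O+]=O (ring-bound O); methanol, CO (acyl O, via the α-methoxy hydroperoxide). The acetyl carbons are the former isopropenyl C–CH3.
Why: Ozonolysis/Criegee rearrangement: only the unhindered, electron-rich isopropenyl reacts because the tetrasubstituted C=C is OTf-deactivated and hindered, and the ring carbon migrates to oxygen with retention, turning the bought stereocentre into C3–OAc (S).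

**Step 5**
Reactants: 5
Product: 6, (1S)-2,2,3,4-tetramethylcyclohex-3-en-1-yl acetate (ring A with the C5=C10 alkene)
Conditions: Me2Zn, Pd(dppf)Cl2 (5 mol %), THF, 60 °C
Reagents that add atoms: dimethylzinc, C[Zn]C
Why: Negishi methylation of the alkenyl triflate; organozinc reagents tolerate the acetate, and 2,6,6-trisubstituted cyclohexenyl triflates are competent coupling partners.

**Step 6**
Reactants: 7, umbelliferone (2.1 equiv); 8, 1,4-dichlorobut-2-yne
Product: 9, 1,4-bis(2-oxo-2H-chromen-7-yloxy)but-2-yne
Conditions: K2CO3, DMF, 60 °C
Reagents that add atoms: none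
Why: Double Williamson ether synthesis on a propargylic dichloride; the symmetric product removes any regiochemical question in step 7.

**Step 7**
Reactants: 9
Product: 10, (E)-2-(tributylstannyl)but-2-ene-1,4-diyl bis(umbelliferyl) ether (the two CH2OAr groups are cis)
Conditions: Bu3SnH, PdCl2(PPh3)2 (2 mol %), THF, 0 °C → rt
Reagents that add atoms: tributyltin hydride, CCCC[SnH](CCCC)CCCC
Why: Pd-catalysed syn-hydrostannation of a symmetric internal alkyne gives one regio- and stereoisomer.

**Step 8**
Reactants: 10
Product: 11, 7,7′-{[(2Z)-2-ethenylbut-2-ene-1,4-diyl]bis(oxy)}bis(2H-chromen-2-one) (C6H2=C7H–C8(C12H2OAr)=C9H–C11H2OAr, with C11 trans to C7)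
Conditions: vinyl bromide, Pd2(dba)3, AsPh3, CuI, DMF, 45 °C
Reagents that add atoms: vinyl bromide, C=CBr
Why: Stille coupling with retention of alkene geometry places C11 in the "outside" position of a 2-substituted diene that readily adopts the s-cis conformation.

**Step 9 (key step)**
Reactants: 6; 11 (1.5 equiv)
Product: 12, (3S,5S,9R,10R)-3-acetoxy-5-methyl-11,12-bis(2-oxo-2H-chromen-7-yloxy)drim-7-ene (cis-decalin; 3-OAc, 5-Me, 10-Me and C11 all β)
Conditions: 2,4,6-tris(4-methoxyphenyl)pyrylium BF4 (5 mol %), CH2Cl2/HFIP 9:1, 455 nm LEDs, −10 °C, Ar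
Reagents that add atoms: none
Why: Proposed new method: the excited pyrylium (E* ≈ +1.8 V vs SCE) should oxidise only the tetraalkyl alkene of 6 (estimated ≈ +1.6–1.7 V; diene and 7-alkoxycoumarin estimated ≥ +1.9 V), and the resulting alkene radical cation acts as the electron-deficient 2π partner toward the neutral s-cis diene, after which the adduct radical cation (a harder-to-oxidise trisubstituted alkene) oxidises the next molecule of 6 (hole chain) with HFIP suppressing allylic deprotonation; the unsubstituted C6 terminus pairs with neopentyl C5 and the substituted C9 terminus with the less hindered C10, suprafacial addition gives the cis fusion, attack occurs anti to the pseudoaxial β-methyl on C4 (fixed by the equatorial C3–OAc) so both angular methyls end β, and a methyls-endo/ring-A-exo geometry puts the outside C11 cis to the methyls; the closest known reaction type is the photoredox, aminium-salt or electrocatalytic radical-cation Diels–Alder of styrenes and enol ethers, not yet shown for a non-conjugated tetraalkyl alkene or for making vicinal quaternary carbons.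

**Step 10**
Reactants: 12
Product: 13, the target as drawn, (3S,5S,9S,10R)
Conditions: Pd2(dba)3·CHCl3 (2.5 mol %), PBu3 (10 mol %), HCO2H/Et3N, THF, 60 °C
Reagents that add atoms: none (formate delivers only H; umbelliferone is released)
Why: Tsuji-type Pd/formate hydrogenolysis: only C12–OAr is allylic (C11–OAr is homoallylic and the C3 acetate is unactivated), and hydride goes to the more substituted allyl terminus (C7) to give the exocyclic C8=C12 alkene without touching a stereocentre.

**Compound list**
1 | (S)-(+)-carvone | CC1=CC[C@@H](CC1=O)C(C)=C | starting material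
2 | (5S)-6-methylcarvone (C6 epimers) | CC1=CC[C@@H](C(C)C1=O)C(C)=C | intermediate
3 | (5R)-6,6-dimethylcarvone | CC1=CC[C@@H](C(C)(C)C1=O)C(C)=C | intermediate
4 | (5R)-2,6,6-trimethyl-5-isopropenylcyclohex-1-enyl triflate | CC1=C(OS(=O)(=O)C(F)(F)F)C(C)(C)[C@@H](C(C)=C)CC1 | intermediate
5 | (1S)-2,2,4-trimethyl-3-(triflyloxy)cyclohex-3-enyl acetate | CC1=C(OS(=O)(=O)C(F)(F)F)C(C)(C)[C@@H](OC(C)=O)CC1 | intermediate
6 | (1S)-2,2,3,4-tetramethylcyclohex-3-enyl acetate | CC1=C(C)C(C)(C)[C@@H](OC(C)=O)CC1 | intermediate
7 | umbelliferone | O=c1ccc2ccc(O)cc2o1 | starting material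
8 | 1,4-dichlorobut-2-yne | ClCC#CCCl | starting material
9 | 1,4-bis(umbelliferyloxy)but-2-yne | O=c1ccc2ccc(OCC#CCOc3ccc4ccc(=O)oc4c3)cc2o1 | intermediate
10 | (E)-2-(tributylstannyl)but-2-ene-1,4-diyl bis(umbelliferyl) ether | CCCC[Sn](CCCC)(CCCC)/C(COc1ccc2ccc(=O)oc2c1)=C/COc1ccc2ccc(=O)oc2c1 | intermediate
11 | (Z)-2-vinylbut-2-ene-1,4-diyl bis(umbelliferyl) ether | C=C/C(COc1ccc2ccc(=O)oc2c1)=C/COc1ccc2ccc(=O)oc2c1 | intermediate
12 | (3S,5S,9R,10R)-3-acetoxy-5-methyl-11,12-bis(umbelliferyloxy)drim-7-ene | O=c1ccc2ccc(OCC3=CC[C@]4(C)C(C)(C)[C@@H](OC(C)=O)CC[C@]4(C)[C@H]3COc3ccc5ccc(=O)oc5c3)cc2o1 | intermediate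
13 | target (as drawn) | C=C1CC[C@]2(C)C(C)(C)[C@@H](OC(C)=O)CC[C@]2(C)[C@H]1COc1ccc2ccc(=O)oc2c1 | target

**Totals**
Total steps: 10.
Longest linear sequence: 7 (1→2→3→4→5→6→12→13).

**Steps most likely to fail**
1. **Step 9 (new reaction).** Risks are allylic deprotonation of the radical cation, the wrong regiochemistry, or no cycloaddition at such a hindered alkene.
   Fallback, using known reactions only and roughly seven steps longer:
   - Stille coupling of 5 with Bu3SnCH2OH gives the β-cyclogeraniol-type allylic alcohol.
   - Johnson orthoester Claisen rearrangement (known on β-cyclogeraniol itself) sets C10 and leaves a C5 exocyclic methylene.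
   - The ester is elaborated to the vinyl ketone.
   - Fe(acac)3/PhSiH3 HAT-initiated Giese cyclisation forms C5–C6 and the C5 methyl with cis fusion.
   - C11 and C12 are then built from the C8 ketone; C9 regio- and stereocontrol in that last stage remains to be worked out.
2. **Step 4.** Risks are ozone selectivity against the enol triflate and the efficiency of the Criegee rearrangement.
   Fallback: cleave the isopropenyl group with OsO4/NaIO4 (sterically selective) to the methyl ketone. Then convert it to the acetate by Baeyer–Villiger oxidation (m-CPBA/NaHCO3, which proceeds with retention; the electron-poor, hindered enol triflate should survive the peracid). This is one step longer.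
3. **Step 10.** Risks are hydride delivery to C12 or Pd–H isomerisation, either of which gives the Δ7 8-methyl isomer.
   Fallback: replace hydride delivery by SE2′ protonation. Pd-catalysed borylation of the allylic aryl ether with B2pin2 gives the C12 allylboronate, and γ-selective protodeboronation (TBAF·3H2O) then gives the exocyclic alkene.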